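The numbers in the tables are simulated from invented constants; noise was put on by code.

Target climbs on a straight line, a zero-order profile, reaching 95.6% at 50.0 min in Saturday's run.

| flask | solid substrate | second substrate | free catalyst | added ligand | remark |
|---|---|---|---|---|---|
| Saturday's | 0.050 M | 0.050 M | 0.34 mM | 0.62 mM | run made earlier |
| Thursday's | 0.050 M | 0.050 M | 0.34 mM | 1.4 mM | run made earlier |
| flask | 0.050 M | 0.0500 M | 0.34 mM | 0.93 mM |  |

| run | time / min | target / % |
|---|---|---|
| Saturday's | 6.00 | 9.1 |
| Saturday's | 8.00 | 11.5 |
| Saturday's | 12.0 | 21.2 |
| Saturday's | 20.0 | 35.1 |
| Saturday's | 30.0 | 55.3 |
| Saturday's | 50.0 | 95.6 |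
| Saturday's | 80.0 | 98.5 |
| Thursday's | 4.00 | 3.2 |
| Thursday's | 12.0 | 21.0 |
| Thursday's | 20.0 | 32.0 |
| Thursday's | 30.0 | 51.7 |
| Thursday's | 40.0 | 71.9 |
| Thursday's | 60.0 | 99.2 |
| Thursday's | 80.0 | 99.9 |

(standard deviation of a reading: 1 percentage point)

- solid substrate is a solid; its amount is given per volume of the solution
- the analysis behind the earlier runs scatters by 1 percentage point, standard deviation
- at the start none of the solid substrate is in solution
- what has only dissolved of solid substrate counts as not reacted
- no earlier run changes the charge of free catalyst; that part of a forecast is a guess
- no earlier run changes the charge of second substrate; that part of a forecast is a guess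

- apparent order in free catalyst when 50% of the solid substrate are converted (what has only dissolved counts as not reacted) (percent change of the rate of making target for one percent more free catalyst charged)
- apparent order in second substrate when 50% of the solid substrate are converted (what has only dissolved counts as not reacted) (percent change of the rate of making target for one percent more second substrate charged)

1. Added ligand. Over the same stretch, 12.0 min to 30.0 min, the slope s is 1.14 h⁻¹ in Saturday's run and 1.02 h⁻¹ in Thursday's, which has more ligand and a lower slope. Then n = −0.129: the ligand sensitivity, the percent change of slope for one percent more added ligand. It is a reading, with a scatter of 1 percentage point in each point behind it. For the flask, the fraction left falls as 1 − s·t, with s = 1.08 h⁻¹, so 50% conversion should come at 0.463 h.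

2. Free catalyst. No run changes its charge. If added ligand takes catalyst out of the round, free catalyst falls by at most the ligand ratio, so the order in catalyst is at least 0.129. This reckoning commits to a small order near that value.

3. Second substrate. No run changes this charge either. Saturday's slope from 30.0 min to 50.0 min is 1.21 h⁻¹. Set against the fraction of target still to come at the middle of each stretch, this gives an order of −0.0669, a reading of the target curve. Neither earlier run reports second substrate, so this order does not carry over to it, and the value of about zero taken here for second substrate is a guess.

4. The forecast gives 0.7 for free catalyst, a figure above this reckoning, and 0.05 for second substrate, holding that more ligand “barely changes the rate”.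

5. The flask gives 0.18 for free catalyst and 4.3 × 10⁻⁴ for second substrate.

    starting material + free catalyst ⇌ catalyst intermediate A (K = 89.0 M⁻¹, k = 13000 M⁻¹ min⁻¹)
    catalyst intermediate A → free catalyst + target (k = 29.0 min⁻¹)
    second substrate + free catalyst ⇌ catalyst intermediate B (K = 330 M⁻¹, k = 750 M⁻¹ min⁻¹)
    catalyst intermediate B → free catalyst + second product (k = 310 min⁻¹)
    solid substrate ⇌ starting material, rate k5*(cs5 - [starting material]) while solid is left; crystals form when [starting material] > cs5 (solubility = 17.0 mM, k = 0.0680 min⁻¹)
    free catalyst + added ligand ⇌ idle complex, settled at all times (K = 930 M⁻¹)

6. The flask reaches 50% conversion at 0.463 h, against 0.463 h from n, and its rate at 0.761 h stands at 1.0 of the rate there. Taken as the order in catalyst, n puts a factor of 0.914 on that time with twice the free catalyst, and that run gives 0.880.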